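All constants were chosen freely; the flask was simulated.

Which flask leads in the share of target among target, isomer of the product A and isomer of the product B, and how large is that share in each?

in all of them: solid substrate 0.40 M; catalyst 1.2 mol%; time 4.0 min
- alder: temperature 60 °C
- oak: temperature 80 °C
- cedar: temperature 40 °C

* which flask leads in share of target in all that became target or isomer of the product A or isomer of the product B ("all alike" within 1.5 percentage points) (alder / oak / cedar / all alike)
* share of target in all that became target or isomer of the product A or isomer of the product B, alder
* share of target in all that became target or isomer of the product A or isomer of the product B, oak
* share of target in all that became target or isomer of the product A or isomer of the product B, cedar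

- solid substrate is a solid; its amount is given per volume of the solution
- at 60 °C the constants are as listed, elsewhere as the activation energies and enthalpies make them
- at the start none of the solid substrate is in solution
- what has only dissolved of solid substrate counts as not reacted

    starting material + catalyst ⇌ target + catalyst, rate k1*[starting material]*[catalyst] forward; the back reaction follows from the equilibrium constant (K1 = 0.42, k1 = 2.4 /M/s, Ea1 = 53.0 kJ/mol, ΔH1 = −25.0 kJ/mol)
    target ⇌ isomer of the product A (K2 = 2.2, k2 = 0.013 /s, Ea2 = 86.0 kJ/mol, ΔH2 = −24.0 kJ/mol)
    isomer of the product A ⇌ isomer of the product B (K3 = 2.2, k3 = 0.0022 /s, Ea3 = 87.0 kJ/mol, ΔH3 = −19.0 kJ/mol)
    isomer of the product B ⇌ starting material (k4 = 0.26 /s, Ea4 = 73.0 kJ/mol)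
    solid substrate ⇌ starting material, rate k5*(cs5 - [starting material]) while solid is left; crystals form when [starting material] > cs5 (cs5 = 0.39 M, k5 = 0.0079 /s)
    (constants at 60 °C)

The solid dissolves into starting material, which the catalyst turns into target. Target goes on to isomer of the product A, that to isomer of the product B, and isomer of the product B returns to starting material, so the dissolved species stand in a ring.

We begin at the hot end. In oak the relaxation half-lives, each step taken alone, are 0.398 s, 0.0879 min and 0.531 min. The longest is short against the 4.0 min of the run, so we expect thermodynamic control there, and rates drop out of the share.

For one part of target, oak then holds 1.35 parts of isomer of the product A and 2.01 parts of isomer of the product B. That gives 23.0 %, which we call the equilibrium share: one part divided by the sum of the parts at that temperature. Being a ratio, it does not ask how much has dissolved.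

At the cold end both constants are larger, so the equilibrium share falls, to 12.4 % for alder. But step 2 speeds up 42 times from cedar to oak, and oak's relaxation half-life of target and isomer of the product A scaled by that factor gives something like 3.69 min for cedar, which is not short against the run. For cedar we therefore commit to no number and to no place in the order.

The forecast named oak, with 12.4 % in alder, 23 % in oak and 3.5 % in cedar, holding for oak that “the system reaches full equilibrium”.

The simulation gives oak in the lead, with 12.3 % in alder, 23.0 % in oak and 3.71 % in cedar.

Oak's 23.0 % stands beside the equilibrium share of 23.0 %, and left ten times as long oak still reads 23.0 %. At 2.00 min, with 26.9 % of the solid substrate undissolved, oak's products already give 22.6 %, again the equilibrium share. The reckoning took two equilibrium constants and a comparison of half-lives with the run.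

For a neighbour flask like oak but kept at 95 °C, the parts become 0.965 and 1.11, so the equilibrium share is 32.6 %, higher than oak's. The simulation gives 32.6 % for that flask.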